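The target hides a repeat: ring B (tetrahydrochromone) and the primed chromone A each carry the same C4(=O)–C3=C2–CH2CH2Ph arm, bonded to C4a and to C4a′. Everything rests on cutting C4a–C4, C4–C3, C4a′–C4′ and C4′–C3′ together. In one operation a twofold carbonylative alkynylation joins a diiodide, two CO and two 4-phenylbut-1-yne units into an open bis-ynone; both pyranone rings close afterwards. The precursor is a 2-iodocyclohex-2-enone (vinyl iodide at C4a, ketone at C8a) whose C8 oxygen bears the aryl ring with its iodide at C4a′, the neighbouring phenol capped as acetate and O6, O7 as silyl ethers.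

Key step: step 8

Remark 1: chromone locants (C5–C8, C4a, C8a; primed for the aromatic chromone) are used for the carbocycle. In the cyclohexenone intermediates, C6, C5, C4, C3, C2 and C1 are the later C8, C7, C6, C5, C4a and C8a.

Remark 2: with O4 and O5 silylated, the cyclohexenones (diiodide 12 included) are (4R,5R,6S) by the CIP rules; an all-S label would describe another diastereomer. The spatial arrangement is that of the target throughout (O7/O8 cis, O6 trans to O7). The letter at the O7 carbon changes between 6, 7 and 19 only because silicon alters the priorities.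

Remark 3: three design choices protect the key step and its surroundings.
- The phenol is carried as its acetate, so that neither ynone can cyclise or be attacked by phenoxide during the coupling.
- O7 carries triisopropylsilyl, which resists 1,2-shift to the neighbouring alkoxide in step 2.
- Ring B is closed before ring A, because a secondary amine would add to C5 of the 2-acylenone.

Assumption: (1S,2S)-bromodiol 1 (the cis-dihydrodiol of bromobenzene) is purchased.

Step 1
Reactants: 1 (1S,2S)-3-bromocyclohexa-3,5-diene-1,2-diol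
Product: 2 (1S,6S)-2-bromo-6-(triisopropylsilyloxy)cyclohexa-2,4-dien-1-ol
Conditions: TIPSOTf (1.05 equiv), 2,6-lutidine, CH2Cl2, −78 °C
Reagents that add atoms: triisopropylsilyl trifluoromethanesulfonate (TIPSOTf), CC(C)[Si](C(C)C)(C(C)C)OS(=O)(=O)C(F)(F)F
Why: Silylation with a silyl triflate at low temperature should take the less hindered hydroxyl distal to the bromoalkene, the lutidine buffer protects the acid-sensitive dienediol, and no stereocentre is touched.

Step 2
Reactants: 2 (1S,6S)-2-bromo-6-(triisopropylsilyloxy)cyclohexa-2,4-dien-1-ol; 3 4-fluoro-3-methoxybenzaldehyde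
Product: 4 4-{[(1S,6S)-2-bromo-6-(triisopropylsilyloxy)cyclohexa-2,4-dien-1-yl]oxy}-3-methoxybenzaldehyde
Conditions: KN(SiMe3)2, THF, −78 °C; then 3, DMF, −40 → 0 °C
Reagents that add atoms: none
Why: Nucleophilic aromatic substitution (SNAr) of the potassium alkoxide at the fluoride para to the formyl group forms the aryl ether without breaking the carbinol C–O bond, so the later C8 keeps its configuration cis to O7.

Step 3
Reactants: 4 4-{[(1S,6S)-2-bromo-6-(triisopropylsilyloxy)cyclohexa-2,4-dien-1-yl]oxy}-3-methoxybenzaldehyde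
Product: 6 (4R,5S,6S)-6-(4-formyl-2-methoxyphenoxy)-4-hydroxy-5-(triisopropylsilyloxy)cyclohex-2-en-1-one, via endoperoxide 5 (not isolated)
Conditions: O2, tetraphenylporphyrin (cat.), hν, CH2Cl2, −78 °C; then thiourea, NaHCO3, MeOH, −78 °C → rt
Reagents that add atoms: dioxygen, O=O
Why: The [4+2] cycloaddition of singlet oxygen should occur on the diene face opposite both oxygen substituents, which sets C6 trans to O7; thiourea reduction of the O–O bond then gives a bromohydrin that collapses to the ketone with loss of HBr, the known behaviour of halodiene endoperoxides.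

Step 4
Reactants: 6 (4R,5S,6S)-6-(4-formyl-2-methoxyphenoxy)-4-hydroxy-5-(triisopropylsilyloxy)cyclohex-2-en-1-one
Product: 7 (4R,5R,6S)-4-(tert-butyldimethylsilyloxy)-6-(4-formyl-2-methoxyphenoxy)-5-(triisopropylsilyloxy)cyclohex-2-en-1-one
Conditions: TBSOTf, 2,6-lutidine, CH2Cl2, −78 °C
Reagents that add atoms: tert-butyldimethylsilyl trifluoromethanesulfonate (TBSOTf), CC(C)(C)[Si](C)(C)OS(=O)(=O)C(F)(F)F
Why: Standard silylation of the gamma-hydroxyl blocks its base-induced isomerisation and places a bulky group on the face that must later be shielded at C5; no stereocentre changes.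

Step 5
Reactants: 7 (4R,5R,6S)-4-(tert-butyldimethylsilyloxy)-6-(4-formyl-2-methoxyphenoxy)-5-(triisopropylsilyloxy)cyclohex-2-en-1-one
Product: 9 (4R,5R,6S)-4-(tert-butyldimethylsilyloxy)-6-(4-hydroxy-2-methoxyphenoxy)-5-(triisopropylsilyloxy)cyclohex-2-en-1-one, via aryl formate 8 (not isolated)
Conditions: mCPBA, NaHCO3, CH2Cl2, 0 °C → rt; then Et3N, MeOH, 0 °C
Reagents that add atoms: 3-chloroperoxybenzoic acid (mCPBA), OOC(=O)c1cccc(Cl)c1
Why: In this Dakin-type Baeyer–Villiger oxidation the electron-rich aryl group migrates to give the formate, which mild methanolysis cleaves, while the electron-poor enone is inert to the peracid.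

Step 6
Reactants: 9 (4R,5R,6S)-4-(tert-butyldimethylsilyloxy)-6-(4-hydroxy-2-methoxyphenoxy)-5-(triisopropylsilyloxy)cyclohex-2-en-1-one
Product: 11 (4R,5R,6S)-6-(4-acetoxy-5-iodo-2-methoxyphenoxy)-4-(tert-butyldimethylsilyloxy)-5-(triisopropylsilyloxy)cyclohex-2-en-1-one, via iodophenol 10 (not isolated)
Conditions: NIS, MeCN, 0 °C; then Ac2O, pyridine, DMAP (cat.), 0 °C → rt
Reagents that add atoms: N-iodosuccinimide (NIS), O=C1CCC(=O)N1I; acetic anhydride, CC(=O)OC(C)=O
Why: Electrophilic aromatic iodination should go ortho to the hydroxyl and para to the methoxy group (the only unhindered activated position, the later C4a′), and acetylation in the same flask caps the phenol.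

Step 7
Reactants: 11 (4R,5R,6S)-6-(4-acetoxy-5-iodo-2-methoxyphenoxy)-4-(tert-butyldimethylsilyloxy)-5-(triisopropylsilyloxy)cyclohex-2-en-1-one
Product: 12 (4R,5R,6S)-6-(4-acetoxy-5-iodo-2-methoxyphenoxy)-4-(tert-butyldimethylsilyloxy)-2-iodo-5-(triisopropylsilyloxy)cyclohex-2-en-1-one
Conditions: I2, pyridine, CH2Cl2, 0 °C → rt
Reagents that add atoms: iodine, II
Why: Pyridine-mediated alpha-iodination of the enone (conjugate addition of pyridine, iodination of the enolate, elimination) is the standard route to 2-iodoenones, and the acetylated arene is too deactivated to be iodinated again.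

Step 8
Reactants: 12 (4R,5R,6S)-6-(4-acetoxy-5-iodo-2-methoxyphenoxy)-4-(tert-butyldimethylsilyloxy)-2-iodo-5-(triisopropylsilyloxy)cyclohex-2-en-1-one; 13 4-phenylbut-1-yne
Product: 14 (4R,5R,6S)-6-[4-acetoxy-2-methoxy-5-(5-phenylpent-2-ynoyl)phenoxy]-4-(tert-butyldimethylsilyloxy)-2-(5-phenylpent-2-ynoyl)-5-(triisopropylsilyloxy)cyclohex-2-en-1-one
Conditions: CO (5 bar), PdCl2(PPh3)2 (10 mol%), CuI (2 mol%), iPr2NEt, dry THF, 25 °C, 13 (2.4 equiv) added slowly
Reagents that add atoms: carbon monoxide, [C-]#[O+]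
Why: Zerovalent palladium, formed in the flask from PdCl2(PPh3)2, inserts into the alkenyl C4a–I and the aryl C4a′–I bonds, CO inserts to give two acylpalladium species, the copper acetylide of 13 transmetalates and reductive elimination releases each alkynyl ketone, so that C4a–C4, C4–C3, C4a′–C4′ and C4′–C3′ form in one operation. The closest known reaction type is the carbonylative Sonogashira coupling of aryl and alkenyl iodides to alkynones, here applied to both iodides of one substrate. No ring closes, because the phenol is held as its acetate and a hindered tertiary amine is the only base, so neither 5-exo nor 6-endo attack on an ynone can begin; no stereocentre is formed. The selectivity needed is chemoselectivity for CO insertion before alkyne transfer at both sites, which CO pressure, the low CuI loading and slow addition of 13 should secure, helped at the aryl site by the electron-rich arylpalladium bond, which inserts CO readily. The stereocentre alpha to the ketone (cyclohexenone C6, the later C8) should survive because iPr2NEt at room temperature is too weak and too hindered to enolise the ketone or to add to the new 2-acylenone.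

Step 9
Reactants: 14 (4R,5R,6S)-6-[4-acetoxy-2-methoxy-5-(5-phenylpent-2-ynoyl)phenoxy]-4-(tert-butyldimethylsilyloxy)-2-(5-phenylpent-2-ynoyl)-5-(triisopropylsilyloxy)cyclohex-2-en-1-one
Product: 16 4-{[(5S,6R,7R,8S)-6-(tert-butyldimethylsilyloxy)-5-hydroxy-4-oxo-2-(2-phenylethyl)-7-(triisopropylsilyloxy)-5,6,7,8-tetrahydro-4H-chromen-8-yl]oxy}-5-methoxy-2-(5-phenylpent-2-ynoyl)phenyl acetate, via hydroxy diketone 15 (not isolated)
Conditions: H2O (20 equiv), Et3N (1 equiv), THF, 0 °C → rt
Reagents that add atoms: water, O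
Why: Proposed new method: water (as hydroxide under amine catalysis) should add to C5 of the alkylidene 1,3-dicarbonyl unit, the most electrophilic site of 14, on the face anti to the adjacent C6 silyloxy group, which sets C5 trans to O6; the enolised 2-alkynoyl diketone 15 should then close through its C8a enol oxygen onto the ynone terminus in an irreversible 6-endo-dig oxa-Michael addition that pulls the reversible hydration forward and removes the C8 ketone alpha-proton problem; the closest known reaction types are the oxa-Michael addition of oxygen nucleophiles to alkylidene 1,3-dicarbonyl compounds and the base-mediated cyclisation of acetylenic 1,3-diketones to 4-pyranones.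

Step 10
Reactants: 16 4-{[(5S,6R,7R,8S)-6-(tert-butyldimethylsilyloxy)-5-hydroxy-4-oxo-2-(2-phenylethyl)-7-(triisopropylsilyloxy)-5,6,7,8-tetrahydro-4H-chromen-8-yl]oxy}-5-methoxy-2-(5-phenylpent-2-ynoyl)phenyl acetate
Product: 18 6-{[(5S,6R,7R,8S)-6-(tert-butyldimethylsilyloxy)-5-hydroxy-4-oxo-2-(2-phenylethyl)-7-(triisopropylsilyloxy)-5,6,7,8-tetrahydro-4H-chromen-8-yl]oxy}-7-methoxy-2-(2-phenylethyl)-4H-chromen-4-one, via enaminone phenol 17 (not isolated)
Conditions: Et2NH (excess), EtOH–THF, rt
Reagents that add atoms: none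
Why: Diethylamine removes the acetate by aminolysis and adds to the aryl ynone to give enaminone 17, whose phenol oxygen then displaces the amine by 6-endo addition–elimination; this is the known secondary-amine route from ortho-acyloxyaryl or ortho-hydroxyaryl ynones to chromones, it excludes 5-exo closure to the aurone, and no stereocentre is touched.

Step 11
Reactants: 18 6-{[(5S,6R,7R,8S)-6-(tert-butyldimethylsilyloxy)-5-hydroxy-4-oxo-2-(2-phenylethyl)-7-(triisopropylsilyloxy)-5,6,7,8-tetrahydro-4H-chromen-8-yl]oxy}-7-methoxy-2-(2-phenylethyl)-4H-chromen-4-one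
Product: 19 6-{[(5S,6R,7S,8S)-5,6,7-trihydroxy-4-oxo-2-(2-phenylethyl)-5,6,7,8-tetrahydro-4H-chromen-8-yl]oxy}-7-methoxy-2-(2-phenylethyl)-4H-chromen-4-one
Conditions: HF·pyridine, pyridine, THF, 0 °C → rt
Reagents that add atoms: none
Why: Fluoride cleaves both secondary silyl ethers through Si–F bond formation, and the pyridine buffer should keep the ionisable C5 carbinol and the C8 aryl ether intact, so no stereocentre changes.

Compound list
1 | (1S,2S)-3-bromocyclohexa-3,5-diene-1,2-diol (cis-diol) | O[C@H]1C=CC=C(Br)[C@H]1O | starting material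
2 | (1S,6S)-2-bromo-6-(triisopropylsilyloxy)cyclohexa-2,4-dien-1-ol (silyl ether on the hydroxyl distal to bromine) | CC(C)[Si](C(C)C)(C(C)C)O[C@H]1C=CC=C(Br)[C@H]1O | intermediate
3 | 4-fluoro-3-methoxybenzaldehyde | COc1cc(C=O)ccc1F | starting material
4 | 4-{[(1S,6S)-2-bromo-6-(triisopropylsilyloxy)cyclohexa-2,4-dien-1-yl]oxy}-3-methoxybenzaldehyde (aryloxy and silyloxy cis) | CC(C)[Si](C(C)C)(C(C)C)O[C@H]1C=CC=C(Br)[C@H]1Oc1ccc(C=O)cc1OC | intermediate
5 | endoperoxide of 4 (not isolated): 1-bromo-2,3-dioxabicyclo[2.2.2]oct-5-ene with the O–O bridge on the face opposite the aryloxy and silyloxy groups | CC(C)[Si](C(C)C)(C(C)C)O[C@H]1[C@H]2C=C[C@](Br)(OO2)[C@H]1Oc1ccc(C=O)cc1OC | intermediate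
6 | (4R,5S,6S)-6-(4-formyl-2-methoxyphenoxy)-4-hydroxy-5-(triisopropylsilyloxy)cyclohex-2-en-1-one | COc1cc(C=O)ccc1O[C@@H]1C(=O)C=C[C@@H](O)[C@@H]1O[Si](C(C)C)(C(C)C)C(C)C | intermediate
7 | (4R,5R,6S)-4-(tert-butyldimethylsilyloxy)-6-(4-formyl-2-methoxyphenoxy)-5-(triisopropylsilyloxy)cyclohex-2-en-1-one | COc1cc(C=O)ccc1O[C@@H]1C(=O)C=C[C@@H](O[Si](C)(C)C(C)(C)C)[C@@H]1O[Si](C(C)C)(C(C)C)C(C)C | intermediate
8 | aryl formate (not isolated): (4R,5R,6S)-4-(tert-butyldimethylsilyloxy)-6-[4-(formyloxy)-2-methoxyphenoxy]-5-(triisopropylsilyloxy)cyclohex-2-en-1-one | COc1cc(OC=O)ccc1O[C@@H]1C(=O)C=C[C@@H](O[Si](C)(C)C(C)(C)C)[C@@H]1O[Si](C(C)C)(C(C)C)C(C)C | intermediate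
9 | (4R,5R,6S)-4-(tert-butyldimethylsilyloxy)-6-(4-hydroxy-2-methoxyphenoxy)-5-(triisopropylsilyloxy)cyclohex-2-en-1-one | COc1cc(O)ccc1O[C@@H]1C(=O)C=C[C@@H](O[Si](C)(C)C(C)(C)C)[C@@H]1O[Si](C(C)C)(C(C)C)C(C)C | intermediate
10 | iodophenol (not isolated): (4R,5R,6S)-4-(tert-butyldimethylsilyloxy)-6-(4-hydroxy-5-iodo-2-methoxyphenoxy)-5-(triisopropylsilyloxy)cyclohex-2-en-1-one | COc1cc(O)c(I)cc1O[C@@H]1C(=O)C=C[C@@H](O[Si](C)(C)C(C)(C)C)[C@@H]1O[Si](C(C)C)(C(C)C)C(C)C | intermediate
11 | (4R,5R,6S)-6-(4-acetoxy-5-iodo-2-methoxyphenoxy)-4-(tert-butyldimethylsilyloxy)-5-(triisopropylsilyloxy)cyclohex-2-en-1-one | COc1cc(OC(C)=O)c(I)cc1O[C@@H]1C(=O)C=C[C@@H](O[Si](C)(C)C(C)(C)C)[C@@H]1O[Si](C(C)C)(C(C)C)C(C)C | intermediate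
12 | (4R,5R,6S)-6-(4-acetoxy-5-iodo-2-methoxyphenoxy)-4-(tert-butyldimethylsilyloxy)-2-iodo-5-(triisopropylsilyloxy)cyclohex-2-en-1-one (diiodide, precursor of the key step) | COc1cc(OC(C)=O)c(I)cc1O[C@@H]1C(=O)C(I)=C[C@@H](O[Si](C)(C)C(C)(C)C)[C@@H]1O[Si](C(C)C)(C(C)C)C(C)C | intermediate
13 | 4-phenylbut-1-yne | C#CCCc1ccccc1 | starting material
14 | (4R,5R,6S)-6-[4-acetoxy-2-methoxy-5-(5-phenylpent-2-ynoyl)phenoxy]-4-(tert-butyldimethylsilyloxy)-2-(5-phenylpent-2-ynoyl)-5-(triisopropylsilyloxy)cyclohex-2-en-1-one (bis-ynone, product of the key step) | COc1cc(OC(C)=O)c(C(=O)C#CCCc2ccccc2)cc1O[C@@H]1C(=O)C(C(=O)C#CCCc2ccccc2)=C[C@@H](O[Si](C)(C)C(C)(C)C)[C@@H]1O[Si](C(C)C)(C(C)C)C(C)C | intermediate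
15 | hydroxy diketone (not isolated), drawn as its C8a enol; chromone locants (5S,6R,7R,8S), C5–OH trans to O6 | COc1cc(OC(C)=O)c(C(=O)C#CCCc2ccccc2)cc1O[C@@H]1C(O)=C(C(=O)C#CCCc2ccccc2)[C@H](O)[C@@H](O[Si](C)(C)C(C)(C)C)[C@@H]1O[Si](C(C)C)(C(C)C)C(C)C | intermediate
16 | 4-{[(5S,6R,7R,8S)-6-(tert-butyldimethylsilyloxy)-5-hydroxy-4-oxo-2-(2-phenylethyl)-7-(triisopropylsilyloxy)-5,6,7,8-tetrahydro-4H-chromen-8-yl]oxy}-5-methoxy-2-(5-phenylpent-2-ynoyl)phenyl acetate | COc1cc(OC(C)=O)c(C(=O)C#CCCc2ccccc2)cc1O[C@@H]1c2oc(CCc3ccccc3)cc(=O)c2[C@H](O)[C@@H](O[Si](C)(C)C(C)(C)C)[C@@H]1O[Si](C(C)C)(C(C)C)C(C)C | intermediate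
17 | enaminone phenol (not isolated): the free phenol of 16 with diethylamine added across the aryl ynone, (E)-3-(diethylamino)-5-phenylpent-2-enoyl arm | COc1cc(O)c(C(=O)/C=C(\CCc2ccccc2)N(CC)CC)cc1O[C@@H]1c2oc(CCc3ccccc3)cc(=O)c2[C@H](O)[C@@H](O[Si](C)(C)C(C)(C)C)[C@@H]1O[Si](C(C)C)(C(C)C)C(C)C | intermediate
18 | 6-{[(5S,6R,7R,8S)-6-(tert-butyldimethylsilyloxy)-5-hydroxy-4-oxo-2-(2-phenylethyl)-7-(triisopropylsilyloxy)-5,6,7,8-tetrahydro-4H-chromen-8-yl]oxy}-7-methoxy-2-(2-phenylethyl)-4H-chromen-4-one | COc1cc2oc(CCc3ccccc3)cc(=O)c2cc1O[C@@H]1c2oc(CCc3ccccc3)cc(=O)c2[C@H](O)[C@@H](O[Si](C)(C)C(C)(C)C)[C@@H]1O[Si](C(C)C)(C(C)C)C(C)C | intermediate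
19 | 6-{[(5S,6R,7S,8S)-5,6,7-trihydroxy-4-oxo-2-(2-phenylethyl)-5,6,7,8-tetrahydro-4H-chromen-8-yl]oxy}-7-methoxy-2-(2-phenylethyl)-4H-chromen-4-one | COc1cc2oc(CCc3ccccc3)cc(=O)c2cc1O[C@@H]1c2oc(CCc3ccccc3)cc(=O)c2[C@H](O)[C@@H](O)[C@@H]1O | target

Total step count: 11
Longest linear sequence: 11 steps (1 → 19); 3 and 13 are purchased and enter directly.

Steps most likely to fail

Step 9 (the proposed method). The water addition may revert before the pyranone closes, the new C5 hydroxyl or water may instead attack the ynone, or the facial preference at C5 may be weak because the 1,3-related O7 group sits on the face that must be attacked. The fallback sets out from 14 and puts the oxygen on C5 irreversibly by known reactions. Weitz–Scheffer epoxidation of the doubly activated alkene with anhydrous tert-butyl hydroperoxide and catalytic DBU in toluene at −20 °C, the peroxide anion attacking C5 anti to the C6 silyloxy group, should give epoxy diketone F1. Samarium diiodide (SmI2, THF–MeOH, −90 °C) should then cleave the C4a–O bond, the known reductive opening of alpha,beta-epoxy ketones to beta-hydroxy ketones, which leaves the C5–O bond and its configuration intact and delivers hydroxy diketone 15. Brief treatment with Et3N in THF closes 15 to 16, where the fallback rejoins the route.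

Step 8. Alkyne transfer may outrun CO insertion at the electron-poor alkenylpalladium centre, which would give direct alkynylation. The amine may also epimerise the alpha-aryloxy carbon or trigger oligomerisation of the 2-acylenone as it forms. The fallback sets out from 12 and 13 and removes both the amine and the copper acetylide. Compound 13 is lithiated (n-BuLi, THF, −78 °C) and quenched with Bu3SnCl to give tributyl(4-phenylbut-1-yn-1-yl)stannane F2. A twofold carbonylative Stille coupling of 12 with F2 (CO 10 bar, PdCl2(PPh3)2, THF, 50 °C), known for aryl and alkenyl iodides, should then give 14 under neutral conditions, where the fallback rejoins the route.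

Step 2. The silyl group may still shift to the neighbouring alkoxide, which would scramble the regiochemistry, or the substitution may be slow enough for the alkoxide to be lost to addition at the aldehyde. The fallback sets out from 2 and forms the ether by two inversions without any alkoxide. A Mitsunobu esterification with 4-nitrobenzoic acid (PPh3, DIAD, THF, 0 °C) inverts the carbinol to give trans 4-nitrobenzoate F3. Methanolysis (K2CO3, MeOH, 0 °C) frees trans alcohol F4. A second Mitsunobu reaction, with vanillin (4-hydroxy-3-methoxybenzaldehyde; PPh3, DIAD, THF), inverts the centre again and should give the cis aryl ether 4, where the fallback rejoins the route.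

Further compounds
F1 | step 9 | epoxy diketone: 2,3-epoxide of 14 (oxirane across C4a–C5 in chromone locants, oxirane oxygen trans to the C6 silyloxy group) | COc1cc(OC(C)=O)c(C(=O)C#CCCc2ccccc2)cc1O[C@@H]1C(=O)[C@]2(C(=O)C#CCCc3ccccc3)O[C@@H]2[C@@H](O[Si](C)(C)C(C)(C)C)[C@@H]1O[Si](C(C)C)(C(C)C)C(C)C
F2 | step 8 | tributyl(4-phenylbut-1-yn-1-yl)stannane | CCCC[Sn](CCCC)(CCCC)C#CCCc1ccccc1
F3 | step 2 | (1R,6S)-2-bromo-6-(triisopropylsilyloxy)cyclohexa-2,4-dien-1-yl 4-nitrobenzoate (ester and silyloxy trans) | CC(C)[Si](C(C)C)(C(C)C)O[C@H]1C=CC=C(Br)[C@@H]1OC(=O)c1ccc(cc1)[N+](=O)[O-]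
F4 | step 2 | (1R,6S)-2-bromo-6-(triisopropylsilyloxy)cyclohexa-2,4-dien-1-ol (hydroxyl and silyloxy trans) | CC(C)[Si](C(C)C)(C(C)C)O[C@H]1C=CC=C(Br)[C@@H]1O
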